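## Analysis of the target

The target **21** is a 2H-chromene: a benzene ring fused to a pyran ring that contains O1, the fully substituted carbon C2 and a cis C3=C4 double bond conjugated with the arene. C2 is the only stereocentre. It is (R), carries a methyl group and a CH2O arm esterified with (E)-ferulic acid, and has no hydrogen, so it must be set once and cannot be corrected later. The benzene ring carries an acetyl group at C6 and a hydroxyl at C7, hydrogen-bonded to each other, with hydrogens at C5 and C8. The sensitive groups are the feruloyl ester with its free phenol and conjugated alkene (no strong base, hydride or hydrogenation late in the route), the electron-rich styrene-type C3=C4 bond (no strong acid) and the methyl ketone. The difficulty is the tertiary alkyl aryl ether at a stereocentre whose two one-carbon arms, C3 and the ester CH2, must be told apart. The strategy rests on the C3=C4 bond: C4 sits on arene carbon C4a and C3 sits next to C2, so both can be aldehyde carbons, and the aldehyde at C3 cannot enolise because C2 has no hydrogen.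

## Retrosynthetic reasoning

**Phenols last (21 to 20).** The two phenolic O–H bonds are revealed in the final step. As silyl ethers in **20** both fall to buffered fluoride, conditions under which the ester, the ketone and the chromene alkene should all be safe.

**Acetyl from bromide (20 to 18, through 19).** The C6–acetyl bond is cut. A ketone would not survive hydride reduction or a reductive carbonyl coupling, whereas an aryl bromide does. The forward reaction is a palladium-catalysed coupling with a tin enol ether and hydrolysis of **19**. It is placed after ester formation so that the labile ortho-silyloxy ketone exists for one step only.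

**Ester C–O bond (18 to 14 and 17).** Cutting the acyl–oxygen bond makes the route convergent. The acid **17** comes from ferulic acid **15** through the doubly silylated **16**. The forward reaction has to acylate a hindered, neopentyl-type primary alcohol without touching the phenol of the acid, hence the silyl ether.

**Primary alcohol from its benzylic ether (14 to 13).** The arm that will carry the ester is protected through the ring closure as a p-methoxybenzyl ether and freed oxidatively, which leaves the aryl silyl ether and the aryl bromide alone.

**C3=C4 (13 to 11, through 12).** This is the central cut. Both alkene carbons become aldehydes in **11**, and a reductive carbonyl coupling closes the pyran ring and makes the alkene in one operation. Cutting here leaves C2 and all four of its bonds untouched, so the ring closure carries no stereochemical or regiochemical question.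

**Two aldehydes from stable precursors (11 to 10 to 8 to 7).** The aryl aldehyde is traced to a nitrile, which also activates the ring for the ether-forming step. The aliphatic aldehyde is traced to a primary alcohol held as a triphenylmethyl ether. The order is detritylation, nitrile reduction (through imine **9**), then oxidation, so that no aldehyde meets a hydride.

**Aryl–oxygen bond (7 to 3 and 6).** The C8a–O1 bond is cut, not the C2–O1 bond. The tertiary alkoxide of **3** displaces the fluoride ortho to the nitrile of **6**, and no bond at the stereocentre is involved. Both arms of **3** carry carbon-based ethers. A silyl ether beside the tertiary alkoxide could shift to it and hand the arylation to a primary oxygen.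

**Arene (6 to 5 to 4).** The para oxygen is already present in **4**, so the ring has only one fluoride to displace. Bromination ortho to the hydroxyl gives **5**, and silylation gives **6**.

**Chiral pool (3 to 2 to 1).** The hydroxyl of **1** is tritylated to **2** and the epoxide is opened at its CH2 group by a benzylic alkoxide. The hydroxymethyl arm of **1** ends as C3 and the epoxide CH2 as the ester-bearing carbon, which fixes (R)-**1** as the enantiomer needed.

## Alternatives that were turned down

**Alternative 1:** The benzene ring is cut at C4a–C5 and C6–C7. In the forward direction an allyl-substituted bis(silyloxy) methoxy diene adds to a terminal ynone and the adduct aromatises by loss of an alcohol, giving the acetyl resorcinol **A1**.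
- For: the acetyl group and both ring oxygens arrive in one step from acyclic pieces, with no halogen, tin or titanium. On arene construction it is stronger than the chosen route.
- Against: the arene is not the problem of this target, since the pattern is available in **4**. **A1** has neither the pyran ring nor the C2 stereocentre. Closing the ring from the ortho-allyl phenol needs an oxidative cyclisation that creates the quaternary C2 from an alkene whose faces differ only by methyl against CH2OSi, so enantiocontrol is left to a late, unsolved step. The substituted diene also costs several steps.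
- Comparison: the chosen route takes C2 from the chiral pool and has only to close a ring around it.

**Alternative 2:** The C4–C4a bond is cut. A cationic phosphine gold catalyst (monovalent gold) activates the alkyne of an enantiopure tertiary aryl propargyl ether and the arene closes the ring to **A2**.
- For: it is the shortest plan, catalytic and redox-neutral, with the acetyl group present from the start. On step economy and mildness of the ring closure it is stronger than the chosen route.
- Against: the enantiopure tertiary propargylic ether has no chiral-pool source and would need an asymmetric alkynylation or a resolution before the same kind of O-arylation. The ether oxygen also has two ortho carbons, and C8, between the two oxygens, is the more electron-rich, so only sterics favours the required attack at C4a.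
- Comparison: the chosen route offers a ring closure with no regiochemical choice, because the two reacting carbons are fixed as aldehydes, and a stereocentre of secure origin.

**Alternative 3:** C4 is treated as a one-carbon insert. A Lewis-acidic metal triflate promotes addition of a silylated diazomethane to the C3 ketone of an enantiopure 2,2-disubstituted benzofuran-3-one, and a 1,2-aryl shift gives the chroman-3-one **A3**.
- For: it shares the bromide and silyl pattern of the chosen route and hence the same endgame. From **A3** the alkene can only form towards C4. It needs no high dilution.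
- Against: the ketone is flanked by the quaternary C2 and deactivated by conjugation with O1 through the arene. Migration of the alkyl carbon C2 in place of the aryl carbon, and epoxide formation, are open competitors. Three more steps (reduction, activation, elimination) are needed to reach C3=C4. The enantiopure benzofuranone requires an asymmetric construction of a quaternary centre next to a ketone.
- Comparison: the chosen route forms the alkene in the ring-closing step itself.

Key step: step 9

Remark: both enantiomers of 2-methylglycidol are taken to be available in high enantiomeric purity; the (R) enantiomer is used because its hydroxymethyl arm becomes C3. The titanium-bound intermediate **12** is drawn as the free diol.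

## Route

Step 1
Reactants: 1 (R)-2-methylglycidol
Product: 2 (S)-2-methyl-2-[(triphenylmethoxy)methyl]oxirane
Conditions: TrCl, Et3N, DMAP (cat.), CH2Cl2, 0 °C → rt
Reagents that add atoms: trityl chloride, ClC(c1ccccc1)(c1ccccc1)c1ccccc1
Why: Tritylation of a primary alcohol under basic conditions, which spares the acid-sensitive 2,2-disubstituted epoxide; the stereocentre is not touched and the descriptor changes from R to S only because the priorities change.

Step 2
Reactants: 2 (S)-2-methyl-2-[(triphenylmethoxy)methyl]oxirane
Product: 3 (S)-1-[(4-methoxyphenyl)methoxy]-2-methyl-3-(triphenylmethoxy)propan-2-ol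
Conditions: 4-methoxybenzyl alcohol, NaH, DMF, 60 °C
Reagents that add atoms: 4-methoxybenzyl alcohol, COc1ccc(CO)cc1
Why: SN2 opening of the epoxide by the benzylic alkoxide at the unsubstituted CH2 group; the C–O bond at the quaternary carbon is not broken, so the configuration is kept. Both arms now carry carbon-based ethers that cannot migrate to the tertiary oxygen.

Step 3
Reactants: 4 2-fluoro-4-hydroxybenzonitrile
Product: 5 5-bromo-2-fluoro-4-hydroxybenzonitrile
Conditions: NBS (1.0 equiv), p-TsOH·H2O (10 mol%), MeCN, 0 °C → rt
Reagents that add atoms: N-bromosuccinimide, BrN1C(=O)CCC1=O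
Why: Electrophilic aromatic bromination ortho to the hydroxyl, the para position being blocked by the nitrile. Of the two ortho carbons, C5 is also para to fluorine and less crowded than C3, which lies between fluorine and oxygen.

Step 4
Reactants: 5 5-bromo-2-fluoro-4-hydroxybenzonitrile
Product: 6 5-bromo-2-fluoro-4-[(triisopropylsilyl)oxy]benzonitrile
Conditions: TIPSCl, imidazole, DMF, rt
Reagents that add atoms: triisopropylsilyl chloride, CC(C)[Si](Cl)(C(C)C)C(C)C
Why: Silylation of an acidic phenol; the bulky triisopropylsilyl group is chosen because it must resist a hindered alkoxide, a hydride and low-valent titanium before it is removed at the end.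

Step 5
Reactants: 3 (S)-1-[(4-methoxyphenyl)methoxy]-2-methyl-3-(triphenylmethoxy)propan-2-ol; 6 5-bromo-2-fluoro-4-[(triisopropylsilyl)oxy]benzonitrile
Product: 7 5-bromo-2-{[(2S)-1-[(4-methoxyphenyl)methoxy]-2-methyl-3-(triphenylmethoxy)propan-2-yl]oxy}-4-[(triisopropylsilyl)oxy]benzonitrile
Conditions: 3, KN(SiMe3)2, THF, 0 °C; then 6, 0 °C → rt
Reagents that add atoms: none
Why: Nucleophilic aromatic substitution of the only fluoride, activated by the ortho nitrile and the para bromine, by a tertiary potassium alkoxide, a known way to make tertiary alkyl aryl ethers. The C2–O bond is not involved, so the configuration is kept, and the hindered alkoxide should prefer the aryl carbon to the shielded silicon.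

Step 6
Reactants: 7 5-bromo-2-{[(2S)-1-[(4-methoxyphenyl)methoxy]-2-methyl-3-(triphenylmethoxy)propan-2-yl]oxy}-4-[(triisopropylsilyl)oxy]benzonitrile
Product: 8 5-bromo-2-{[(2R)-1-hydroxy-3-[(4-methoxyphenyl)methoxy]-2-methylpropan-2-yl]oxy}-4-[(triisopropylsilyl)oxy]benzonitrile
Conditions: p-TsOH·H2O (cat.), MeOH/CH2Cl2 (1:1), rt
Reagents that add atoms: none
Why: Acid-catalysed solvolysis of the trityl ether through the trityl cation, trapped by methanol; the p-methoxybenzyl ether, the aryl silyl ether and the tertiary aryl ether (deactivated towards ionisation by two β-oxygens) are stable to catalytic sulfonic acid at room temperature.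

Step 7
Reactants: 8 5-bromo-2-{[(2R)-1-hydroxy-3-[(4-methoxyphenyl)methoxy]-2-methylpropan-2-yl]oxy}-4-[(triisopropylsilyl)oxy]benzonitrile
Product: 10 5-bromo-2-{[(2R)-1-hydroxy-3-[(4-methoxyphenyl)methoxy]-2-methylpropan-2-yl]oxy}-4-[(triisopropylsilyl)oxy]benzaldehyde, via aldimine 9 (not isolated)
Conditions: i-Bu2AlH (2.5 equiv), CH2Cl2, −78 → 0 °C; then 1 M HCl, 0 °C
Reagents that add atoms: water, O
Why: Partial reduction of an aryl nitrile with diisobutylaluminium hydride stops at the N-aluminated imine, which dilute acid hydrolyses to the aldehyde; the first equivalent of hydride is consumed by the free hydroxyl, and ethers, silyl ether and aryl bromide are inert.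

Step 8
Reactants: 10 5-bromo-2-{[(2R)-1-hydroxy-3-[(4-methoxyphenyl)methoxy]-2-methylpropan-2-yl]oxy}-4-[(triisopropylsilyl)oxy]benzaldehyde
Product: 11 5-bromo-2-{[(2S)-1-[(4-methoxyphenyl)methoxy]-2-methyl-3-oxopropan-2-yl]oxy}-4-[(triisopropylsilyl)oxy]benzaldehyde
Conditions: Dess–Martin periodinane, NaHCO3, CH2Cl2, 0 °C → rt
Reagents that add atoms: none
Why: Dess–Martin oxidation of a hindered primary alcohol to the aldehyde under buffered, non-basic conditions; the new aldehyde has no α-hydrogen and cannot enolise, epimerise or eliminate.

Step 9
Reactants: 11 5-bromo-2-{[(2S)-1-[(4-methoxyphenyl)methoxy]-2-methyl-3-oxopropan-2-yl]oxy}-4-[(triisopropylsilyl)oxy]benzaldehyde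
Product: 13 (R)-6-bromo-2-{[(4-methoxyphenyl)methoxy]methyl}-2-methyl-7-[(triisopropylsilyl)oxy]-2H-chromene, via titanium diolate 12 (not isolated)
Conditions: TiCl3(DME)1.5 (10 equiv), Zn–Cu couple (30 equiv), DME, reflux, 3 h; then 11 in DME by syringe pump over 24 h (final ca. 0.003 M), reflux 4 h
Reagents that add atoms: none
Why: Intramolecular McMurry coupling: low-valent titanium made from TiCl3 (trivalent titanium) and Zn–Cu transfers an electron first to the aryl aldehyde, the easier carbonyl to reduce, and the titanium-bound ketyl at C4 adds to the aliphatic aldehyde carbon C3 held close by the ether link, giving the titanium diolate 12. At reflux the diolate is deoxygenated on the titanium surface; the benzylic C4–O bond should break first, so that loss of the second oxygen from C3 ends in the alkene and not in expulsion of a β-oxygen substituent. The closest known reaction type is the titanium-mediated reductive cyclisation of dialdehydes and keto aldehydes to cycloalkenes, for which heteroatom-containing tethers are accepted. The pyran ring closes by carbonyl–carbonyl coupling in a 6-exo-trig sense (the oxygen of the attacked carbonyl stays outside the ring), and a six-membered ring can hold only the cis alkene, so no alkene geometry has to be controlled. No stereocentre is created; C2 has no hydrogen and none of its four bonds takes part, so the configuration brought in from 1 is kept. The step needs cyclisation to win over intermolecular coupling, which slow addition at high dilution secures, and it needs the α-aryloxy aldehyde to be captured before it is reduced on its own, which the lower reduction potential of the aryl aldehyde and the closeness of the two carbonyls secure. The aryl bromide, the benzylic ether and the aryl silyl ether are of kinds that low-valent titanium normally leaves alone.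

Step 10
Reactants: 13 (R)-6-bromo-2-{[(4-methoxyphenyl)methoxy]methyl}-2-methyl-7-[(triisopropylsilyl)oxy]-2H-chromene
Product: 14 [(2R)-6-bromo-2-methyl-7-[(triisopropylsilyl)oxy]-2H-chromen-2-yl]methanol
Conditions: DDQ, CH2Cl2/pH 7 buffer (10:1), 0 °C → rt
Reagents that add atoms: none
Why: Oxidative cleavage of the p-methoxybenzyl ether by hydride abstraction and hydrolysis of the resulting oxocarbenium ion; the chromene has no allylic or benzylic hydrogen for the quinone to abstract, and the aryl silyl ether is untouched at neutral pH.

Step 11
Reactants: 15 (E)-ferulic acid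
Product: 17 (E)-3-{4-[(tert-butyldimethylsilyl)oxy]-3-methoxyphenyl}prop-2-enoic acid, via bis-silyl derivative 16 (not isolated)
Conditions: TBSCl (2.5 equiv), imidazole, DMF, rt; then AcOH/THF/H2O, rt
Reagents that add atoms: tert-butyldimethylsilyl chloride, CC(C)(C)[Si](C)(C)Cl
Why: Silylation of both the phenol and the acid, followed by selective hydrolysis of the far more labile silyl ester under mild acid, which leaves the aryl silyl ether in place.

Step 12
Reactants: 14 [(2R)-6-bromo-2-methyl-7-[(triisopropylsilyl)oxy]-2H-chromen-2-yl]methanol; 17 (E)-3-{4-[(tert-butyldimethylsilyl)oxy]-3-methoxyphenyl}prop-2-enoic acid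
Product: 18 [(2R)-6-bromo-2-methyl-7-[(triisopropylsilyl)oxy]-2H-chromen-2-yl]methyl (E)-3-{4-[(tert-butyldimethylsilyl)oxy]-3-methoxyphenyl}prop-2-enoate
Conditions: EDC·HCl, DMAP, CH2Cl2, 0 °C → rt
Reagents that add atoms: none
Why: Steglich esterification; the acylpyridinium ion formed from the carbodiimide-activated acid is reactive enough for a neopentyl-type primary alcohol, and the alkene geometry of the acid is not affected.

Step 13
Reactants: 18 [(2R)-6-bromo-2-methyl-7-[(triisopropylsilyl)oxy]-2H-chromen-2-yl]methyl (E)-3-{4-[(tert-butyldimethylsilyl)oxy]-3-methoxyphenyl}prop-2-enoate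
Product: 20 [(2R)-6-acetyl-2-methyl-7-[(triisopropylsilyl)oxy]-2H-chromen-2-yl]methyl (E)-3-{4-[(tert-butyldimethylsilyl)oxy]-3-methoxyphenyl}prop-2-enoate, via enol ether 19 (not isolated)
Conditions: Bu3Sn(C(OEt)=CH2), Pd(PPh3)4 (5 mol%), toluene, 100 °C; then 1 M HCl, THF, rt
Reagents that add atoms: tributyl(1-ethoxyvinyl)stannane, CCCC[Sn](CCCC)(CCCC)C(=C)OCC; water, O
Why: Stille coupling (oxidative addition of zerovalent palladium into the aryl bromide, transmetalation, reductive elimination) gives enol ether 19, which dilute acid hydrolyses to the methyl ketone. The conditions are fluoride-free and neutral, so the silyl ethers and the ester survive, and the β-substituted cinnamate is a poor Heck acceptor.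

Step 14
Reactants: 20 [(2R)-6-acetyl-2-methyl-7-[(triisopropylsilyl)oxy]-2H-chromen-2-yl]methyl (E)-3-{4-[(tert-butyldimethylsilyl)oxy]-3-methoxyphenyl}prop-2-enoate
Product: 21 [(2R)-6-acetyl-7-hydroxy-2-methyl-2H-chromen-2-yl]methyl (E)-3-(4-hydroxy-3-methoxyphenyl)prop-2-enoate
Conditions: Bu4NF (2.5 equiv), AcOH (3 equiv), THF, 0 °C
Reagents that add atoms: none
Why: Fluoride cleaves both aryl silyl ethers, whose phenoxides (one ortho to the ketone, one vinylogous to the ester) leave silicon easily; acetic acid protonates the phenoxides as they form so that the feruloyl ester is neither cleaved nor transesterified.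

## Compound list

1 | (R)-2-methylglycidol, [(2R)-2-methyloxiran-2-yl]methanol | OC[C@]1(C)CO1 | starting material
2 | (S)-2-methyl-2-[(triphenylmethoxy)methyl]oxirane | C(c1ccccc1)(c1ccccc1)(c1ccccc1)OC[C@]1(C)CO1 | intermediate
3 | (S)-1-[(4-methoxyphenyl)methoxy]-2-methyl-3-(triphenylmethoxy)propan-2-ol | COc1ccc(COC[C@@](O)(C)COC(c2ccccc2)(c2ccccc2)c2ccccc2)cc1 | intermediate
4 | 2-fluoro-4-hydroxybenzonitrile | N#Cc1ccc(O)cc1F | starting material
5 | 5-bromo-2-fluoro-4-hydroxybenzonitrile | N#Cc1cc(Br)c(O)cc1F | intermediate
6 | 5-bromo-2-fluoro-4-[(triisopropylsilyl)oxy]benzonitrile | N#Cc1cc(Br)c(O[Si](C(C)C)(C(C)C)C(C)C)cc1F | intermediate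
7 | 5-bromo-2-{[(2S)-1-[(4-methoxyphenyl)methoxy]-2-methyl-3-(triphenylmethoxy)propan-2-yl]oxy}-4-[(triisopropylsilyl)oxy]benzonitrile | COc1ccc(COC[C@@](Oc2cc(O[Si](C(C)C)(C(C)C)C(C)C)c(Br)cc2C#N)(C)COC(c2ccccc2)(c2ccccc2)c2ccccc2)cc1 | intermediate
8 | 5-bromo-2-{[(2R)-1-hydroxy-3-[(4-methoxyphenyl)methoxy]-2-methylpropan-2-yl]oxy}-4-[(triisopropylsilyl)oxy]benzonitrile | COc1ccc(COC[C@@](Oc2cc(O[Si](C(C)C)(C(C)C)C(C)C)c(Br)cc2C#N)(C)CO)cc1 | intermediate
9 | aldimine of 10 (N–H imine in place of the aryl aldehyde, (2R) side chain), formed on the aluminium | COc1ccc(COC[C@@](Oc2cc(O[Si](C(C)C)(C(C)C)C(C)C)c(Br)cc2C=N)(C)CO)cc1 | intermediate (not isolated)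
10 | 5-bromo-2-{[(2R)-1-hydroxy-3-[(4-methoxyphenyl)methoxy]-2-methylpropan-2-yl]oxy}-4-[(triisopropylsilyl)oxy]benzaldehyde | COc1ccc(COC[C@@](Oc2cc(O[Si](C(C)C)(C(C)C)C(C)C)c(Br)cc2C=O)(C)CO)cc1 | intermediate
11 | 5-bromo-2-{[(2S)-1-[(4-methoxyphenyl)methoxy]-2-methyl-3-oxopropan-2-yl]oxy}-4-[(triisopropylsilyl)oxy]benzaldehyde | COc1ccc(COC[C@@](Oc2cc(O[Si](C(C)C)(C(C)C)C(C)C)c(Br)cc2C=O)(C)C=O)cc1 | intermediate (key-step precursor)
12 | titanium-bound (2S)-6-bromo-2-{[(4-methoxyphenyl)methoxy]methyl}-2-methyl-7-[(triisopropylsilyl)oxy]-3,4-dihydro-2H-chromene-3,4-diolate, drawn as the free diol, C3 and C4 not controlled | COc1ccc(COC[C@@]2(C)C(O)C(O)c3cc(Br)c(O[Si](C(C)C)(C(C)C)C(C)C)cc3O2)cc1 | intermediate (not isolated)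
13 | (R)-6-bromo-2-{[(4-methoxyphenyl)methoxy]methyl}-2-methyl-7-[(triisopropylsilyl)oxy]-2H-chromene | COc1ccc(COC[C@@]2(C)C=Cc3cc(Br)c(O[Si](C(C)C)(C(C)C)C(C)C)cc3O2)cc1 | intermediate (key-step product)
14 | [(2R)-6-bromo-2-methyl-7-[(triisopropylsilyl)oxy]-2H-chromen-2-yl]methanol | OC[C@@]1(C)C=Cc2cc(Br)c(O[Si](C(C)C)(C(C)C)C(C)C)cc2O1 | intermediate
15 | (E)-ferulic acid | COc1cc(/C=C/C(=O)O)ccc1O | starting material
16 | tert-butyldimethylsilyl (E)-3-{4-[(tert-butyldimethylsilyl)oxy]-3-methoxyphenyl}prop-2-enoate | COc1cc(/C=C/C(=O)O[Si](C)(C)C(C)(C)C)ccc1O[Si](C)(C)C(C)(C)C | intermediate (not isolated)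
17 | (E)-3-{4-[(tert-butyldimethylsilyl)oxy]-3-methoxyphenyl}prop-2-enoic acid | COc1cc(/C=C/C(=O)O)ccc1O[Si](C)(C)C(C)(C)C | intermediate
18 | [(2R)-6-bromo-2-methyl-7-[(triisopropylsilyl)oxy]-2H-chromen-2-yl]methyl (E)-3-{4-[(tert-butyldimethylsilyl)oxy]-3-methoxyphenyl}prop-2-enoate | COc1cc(/C=C/C(=O)OC[C@@]2(C)C=Cc3cc(Br)c(O[Si](C(C)C)(C(C)C)C(C)C)cc3O2)ccc1O[Si](C)(C)C(C)(C)C | intermediate
19 | [(2R)-6-(1-ethoxyethenyl)-2-methyl-7-[(triisopropylsilyl)oxy]-2H-chromen-2-yl]methyl (E)-3-{4-[(tert-butyldimethylsilyl)oxy]-3-methoxyphenyl}prop-2-enoate | COc1cc(/C=C/C(=O)OC[C@@]2(C)C=Cc3cc(C(=C)OCC)c(O[Si](C(C)C)(C(C)C)C(C)C)cc3O2)ccc1O[Si](C)(C)C(C)(C)C | intermediate (not isolated)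
20 | [(2R)-6-acetyl-2-methyl-7-[(triisopropylsilyl)oxy]-2H-chromen-2-yl]methyl (E)-3-{4-[(tert-butyldimethylsilyl)oxy]-3-methoxyphenyl}prop-2-enoate | COc1cc(/C=C/C(=O)OC[C@@]2(C)C=Cc3cc(C(C)=O)c(O[Si](C(C)C)(C(C)C)C(C)C)cc3O2)ccc1O[Si](C)(C)C(C)(C)C | intermediate
21 | [(2R)-6-acetyl-7-hydroxy-2-methyl-2H-chromen-2-yl]methyl (E)-3-(4-hydroxy-3-methoxyphenyl)prop-2-enoate | COc1cc(/C=C/C(=O)OC[C@@]2(C)C=Cc3cc(C(C)=O)c(O)cc3O2)ccc1O | target

## Step count and least certain steps

Total step count: 14. Longest linear sequence: 11 steps (steps 1, 2, 5 to 10, 12 to 14, from **1**).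

**Step 9 (key step).** The most likely failures are intermolecular reductive coupling to dimers and oligomers, a stop at the diol stage **12** without deoxygenation, and reductive cleavage of the C2–O1 bond if the aliphatic aldehyde is reduced before it is captured. All three follow from the need to run a slow, heterogeneous, strongly reducing reaction on a substrate with an oxygen leaving group next to one carbonyl. Fallback: from **11**, double methylenation with the ylide from methyltriphenylphosphonium bromide and KN(SiMe3)2 should give the diene 1-bromo-5-ethenyl-4-{[(2R)-1-[(4-methoxyphenyl)methoxy]-2-methylbut-3-en-2-yl]oxy}-2-[(triisopropylsilyl)oxy]benzene F1. Ring-closing metathesis of F1 with the second-generation Grubbs catalyst in CH2Cl2 forms the same C3=C4 bond with loss of ethene and comes back to the route at **13**.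

**Step 5.** Two processes threaten it: slow attack by a hindered tertiary alkoxide, and loss of the triisopropylsilyl group to alkoxide or to the fluoride set free, which leaves a phenoxide that shuts the ring off from substitution. Fallback: from **5**, the phenol is protected as the base-stable acetal 5-bromo-2-fluoro-4-(methoxymethoxy)benzonitrile F2 (MeOCH2Cl, i-Pr2NEt). The potassium alkoxide of **3** displaces its fluoride to give 5-bromo-2-{[(2S)-1-[(4-methoxyphenyl)methoxy]-2-methyl-3-(triphenylmethoxy)propan-2-yl]oxy}-4-(methoxymethoxy)benzonitrile F3. HCl in MeOH/THF removes the trityl ether and the aryl acetal together to give 5-bromo-4-hydroxy-2-{[(2R)-1-hydroxy-3-[(4-methoxyphenyl)methoxy]-2-methylpropan-2-yl]oxy}benzonitrile F4. Silylation of the much more acidic phenol with TIPSCl and Et3N at 0 °C returns to the route at **8**.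

**Step 13.** Oxidative addition next to the bulky silyloxy group on an electron-rich ring may be slow, so that destannylation of the reagent, a Heck-type reaction at the cinnamate or partial desilylation during the acid hydrolysis compete. Fallback: the acetyl group is brought in before the ester, without palladium. From **13**, bromine–lithium exchange (n-BuLi, THF, −78 °C, where the bulky silyl group should not shift from oxygen to carbon) and acylation with N-methoxy-N-methylacetamide should give 1-[(2R)-2-{[(4-methoxyphenyl)methoxy]methyl}-2-methyl-7-[(triisopropylsilyl)oxy]-2H-chromen-6-yl]ethanone F5. DDQ then frees 1-[(2R)-2-(hydroxymethyl)-2-methyl-7-[(triisopropylsilyl)oxy]-2H-chromen-6-yl]ethanone F6, and esterification of F6 with **17** (EDC·HCl, DMAP) comes back to the route at **20**.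

**Step 3.** Bromination may go partly to C3 or proceed to the dibromide, because the first bromine barely deactivates the phenol. Fallback: the oxygen is introduced on a ring that already carries the bromine. Commercial 5-bromo-2,4-difluorobenzonitrile F7 is treated with the sodium alkoxide of 2-(methylsulfonyl)ethanol (NaH, DMF, 0 °C → rt), which should displace the fluoride para to the nitrile and ortho to bromine. The resulting 5-bromo-2-fluoro-4-[2-(methylsulfonyl)ethoxy]benzonitrile F8 loses methyl vinyl sulfone under the same basic conditions and gives, after acidification, **5**, where the route is rejoined.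

## Further compounds

F1 | step 9 | 1-bromo-5-ethenyl-4-{[(2R)-1-[(4-methoxyphenyl)methoxy]-2-methylbut-3-en-2-yl]oxy}-2-[(triisopropylsilyl)oxy]benzene | COc1ccc(COC[C@@](Oc2cc(O[Si](C(C)C)(C(C)C)C(C)C)c(Br)cc2C=C)(C)C=C)cc1
F2 | step 5 | 5-bromo-2-fluoro-4-(methoxymethoxy)benzonitrile | COCOc1cc(F)c(C#N)cc1Br
F3 | step 5 | 5-bromo-2-{[(2S)-1-[(4-methoxyphenyl)methoxy]-2-methyl-3-(triphenylmethoxy)propan-2-yl]oxy}-4-(methoxymethoxy)benzonitrile | COc1ccc(COC[C@@](Oc2cc(OCOC)c(Br)cc2C#N)(C)COC(c2ccccc2)(c2ccccc2)c2ccccc2)cc1
F4 | step 5 | 5-bromo-4-hydroxy-2-{[(2R)-1-hydroxy-3-[(4-methoxyphenyl)methoxy]-2-methylpropan-2-yl]oxy}benzonitrile | COc1ccc(COC[C@@](Oc2cc(O)c(Br)cc2C#N)(C)CO)cc1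
F5 | step 13 | 1-[(2R)-2-{[(4-methoxyphenyl)methoxy]methyl}-2-methyl-7-[(triisopropylsilyl)oxy]-2H-chromen-6-yl]ethanone | COc1ccc(COC[C@@]2(C)C=Cc3cc(C(C)=O)c(O[Si](C(C)C)(C(C)C)C(C)C)cc3O2)cc1
F6 | step 13 | 1-[(2R)-2-(hydroxymethyl)-2-methyl-7-[(triisopropylsilyl)oxy]-2H-chromen-6-yl]ethanone | OC[C@@]1(C)C=Cc2cc(C(C)=O)c(O[Si](C(C)C)(C(C)C)C(C)C)cc2O1
F7 | step 3 | 5-bromo-2,4-difluorobenzonitrile (commercial starting material of the fallback) | N#Cc1cc(Br)c(F)cc1F
F8 | step 3 | 5-bromo-2-fluoro-4-[2-(methylsulfonyl)ethoxy]benzonitrile | CS(=O)(=O)CCOc1cc(F)c(C#N)cc1Br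
A1 | alternative 1 | (E)-1-[5-(4-(tert-butyldimethylsilyloxy)-3-methylbut-2-enyl)-2,4-dihydroxyphenyl]ethanone | CC(=O)c1cc(C/C=C(\C)CO[Si](C)(C)C(C)(C)C)c(O)cc1O
A2 | alternative 2 | (R)-1-[2-((tert-butyldimethylsilyloxy)methyl)-7-(methoxymethoxy)-2-methyl-2H-chromen-6-yl]ethanone | CC(C)(C)[Si](C)(C)OC[C@@]1(C)C=Cc2cc(C(C)=O)c(OCOC)cc2O1
A3 | alternative 3 | (S)-6-bromo-2-((tert-butyldimethylsilyloxy)methyl)-2-methyl-7-(triisopropylsilyloxy)chroman-3-one | CC(C)(C)[Si](C)(C)OC[C@@]1(C)C(=O)Cc2cc(Br)c(O[Si](C(C)C)(C(C)C)C(C)C)cc2O1
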